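At 40.0 min I read the west run, which differs from the flask by its lower charge of free catalyst, and it shows target 12%, or 2.40 mM.

in all of them: added ligand 1.6 mM

| charge | starting material | coupling partner | free catalyst | remark |
|---|---|---|---|---|
| south-west | 10 mM | 20 mM | 1 mM | run made earlier |
| east | 40 mM | 20 mM | 1 mM | run made earlier |
| west | 20 mM | 20 mM | 0.50 mM | run made earlier |
| flask | 20 mM | 20.0 mM | 1.0 mM |  |
- south-west (time / min: target / %, starting material / %): 2.50: 3, 91; 8.00: 14, 87; 12.0: 13, 88; 20.0: 19, 80; 30.0: 27, 70; 40.0: 32, 75
- east (time / min: target / %, starting material / %): 3.00: 3, 93; 5.00: 0, 95; 8.00: 6, 92; 12.0: 9, 88; 20.0: 14, 90; 40.0: 20, 75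
- west (time / min: target / %, starting material / %): 3.00: 0, 99; 10.0: 5, 95; 15.0: 9, 93; 25.0: 6, 89; 40.0: 12, 88

(scatter of a reading: 2 percentage points)
- factor on the rate of making target when 20% of the starting material are converted if free catalyst is charged twice over
- factor on the rate when 20% of the starting material are converted if free catalyst is charged at 10 mM instead


The flask has no readings, but its c(starting material) lies midway on a logarithmic scale between the south-west and east runs. These hold 3.20 mM and 8.00 mM of target at the same time, so I take their geometric mean as my own estimate for the flask:

c(target) = 5.06 mM

That is about twice the west reading, and the catalyst charge of the flask is twice that of the west run, though each reading carries a scatter of 2 percentage points. To see whether this continues, I carry one number: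

ligand per catalyst = c(added ligand) / c(free catalyst) = 1.60

I suppose that one ligand holds one catalyst, so the zero of this scale is parity, a value of one. The west run stands at 3.20, and like the flask it lies above parity, so in both the ligand charged covers the catalyst charged by count. The doubled charge stands at 0.800, and the charge of 10 mM at 0.160. Both lie below parity, so on my supposition the ligand is there the limiting reagent of the binding, and at least 0.400 mM of the doubled charge stays unbound by ligand. A rate that simply follows the charge gives factors of 2 and 10.0. I expect more than 2 on doubling, and at the large charge I keep 10.0 as my reference figure, without a claim on which side of it the flask falls.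

The forecast gives 2.2 and 12, both above the proportional figures, “with wide uncertainty on the extrapolation”.

The simulation gives 3.80 on doubling and 8.76 at 10 mM.

    starting material + free catalyst ⇌ catalyst intermediate A (K = 48.0 M⁻¹, k = 2.30 M⁻¹ s⁻¹)
    catalyst intermediate A ⇌ catalyst intermediate B (K = 0.870, k = 0.0520 s⁻¹)
    coupling partner + catalyst intermediate B → catalyst intermediate C (k = 2.10 M⁻¹ s⁻¹)
    catalyst intermediate C → free catalyst + target (k = 0.0390 s⁻¹)
    free catalyst + added ligand ⇌ idle complex (K = 6000 M⁻¹, k = 3.10 M⁻¹ s⁻¹)

At 0.500 h, near the moment asked about, the idle complex holds 70.3% of the catalyst in the flask, and this off-cycle form leaves 29.7% in the other forms. On doubling the charge of the flask, where ligand per catalyst falls to 0.800, the rate per catalyst charged rises by a factor of 1.90. At 10 mM, a ligand per catalyst of 0.160 allows the idle complex at most that fraction of the catalyst, yet the rate per catalyst charged stands at 0.876 of the flask's.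

The data are simulated for substances that don't exist; scatter was added.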